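Time is the unit here: give each way out of a species its half-life, and you can read off the race between the exits.

in all of them: time 20 d
- blue: Q 0.050 M (in portions, 5, over 12 d); Z 0.200 M; first portion at the start, last at 12 d
- green: Q 0.050 M; Z 0.200 M; everything together at the start
- violet: Q 0.050 M; Z 0.200 M (fed, over 12 d); all else is in the flask from the start; the feed brings no volume worth counting
- teal: Q 0.050 M (fed, over 30 h); Z 0.200 M; all else is in the flask from the start; the feed brings no volume worth counting
- grey: Q 0.050 M (fed, over 12 d); Z 0.200 M; all else is in the flask from the start; the feed brings no volume worth counting

    Z + Z.X ⇌ Z.Z.X (K1 = 1.4 /M, k1 = 0.078 /M/h)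
    X → E (k2 = 0.011 /h)
    Q → L (k3 = 0.032 /h)
    Z + X ⇌ Z.X (K4 = 2.2 /M, k4 = 0.30 /M/h)
    L ⇌ X (K5 = 0.99, k5 = 0.0088 /h)
    Z + X → G (k6 = 0.043 /M/h)

* the flask with the highest share of E in E plus G ("all alike" if they lie within 1.5 percentage points) (blue / green / violet / teal / grey / all alike)
* share of E in E plus G at the end, blue
* share of E in E plus G at the end, green
* share of E in E plus G at the end, violet
* share of E in E plus G at the end, teal
* share of E in E plus G at the end, grey

First ask which constants have to be known well. The steps from Q through L to X set when X appears, but E and G both grow from the same free X, at each moment in the ratio of their two rates. An error in those steps therefore moves the calendar and leaves that ratio, at a given Z, as it was, though in violet the calendar is set against the Z feed, so there it still counts. The equilibria that hold X as Z.X and Z.Z.X act the same way, except through the Z they hold. What must be right is the pair X → E (k2 = 0.011 /h) and Z + X → G (k6 = 0.043 /M/h), together with z, the free Z as a fraction of its charge. Q's charge is a quarter of Z's, so were every Q to end as G, with one Z taken each, z would end at 75.0%, and where Z is there from the start, you may treat the step to G as pseudo-first-order.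

Now the numbers. X goes to E with a half-life of 2.63 d and, at z of one, to G with a half-life of 3.36 d. Your share of E is then tG/(tG + z·tE), which at z of one gives 56.1%. Call this half-life ratio the branch share. Were the step to G faster by a factor of 2, it would read 39.0%, so this is the pair to measure.

My reckoning puts blue, green, teal and grey at 56.1% or somewhat above, as z falls below one. Violet's feed lasts 3.66 forward half-lives of L, and if I take z as rising steadily from zero to one, I reckon it at about half during the feed, which gives 71.9%. I would commit to less than that for violet, because L's forward half-life of 3.28 d is shorter than the feed by too little to keep X from passing late in the feed, at z above half.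

The forecast reasons that “Only feeding Z slowly keeps [Z] low while most of the X passes through”. It gives 58% for blue, 58.5% for green, 71% for violet, 58.5% for teal and 57.5% for grey, and names violet.

The simulation gives 57.4% for blue, 57.7% for green, 68.2% for violet, 57.7% for teal and 57.4% for grey, so violet leads green by 10 percentage points.

Over the first 12.0 d of violet, z averaged 47.5%, where the branch share reads 72.9%, and the steps to E and G ran on X as it came from L. At 20.0 d violet's Z stood at 92.6% of its charge, with L at 9.04% and X at 3.92% of the Q charged still on the way, and at 200 d its share reads 66.6%.

Take the same flask as blue with Z at 0.050 M, a quarter of blue's charge: the branch share gives 83.7%. The computed result there is 84.5%.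

The constants used here belong to no real substance; the run is a simulation.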